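**Retrosynthetic overview**
- Target ⇒ its ring A monomethyl ether by a final O-demethylation. The methyl group leaves only one phenol OH free to act as nucleophile in the coupling.
- Key disconnection, the diaryl ether C–O bond ⇒ 2,3,5-tribromo-4-methoxyphenol (ring A) + 2,3,5-tribromo-1,4-benzoquinone (ring B). The ether is their exact 1:1 adduct, formed by a new redox-neutral hydroaryloxylation at the only quinone C–H.
- The quinone ⇒ the same tribromomethoxyphenol by oxidative demethylation, so both halves come from one building block.
- Tribromomethoxyphenol ⇒ 3,5-dibromo-4-methoxyphenol (ortho-bromination) ⇒ arylboronate (oxidation) ⇒ 2,6-dibromoanisole (sterically controlled C–H borylation).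
- No ring is built, since both benzene rings are bought in 2,6-dibromoanisole. Ring A is finished first; ring B is made from it by dearomatising oxidation and is re-aromatised in the coupling.

Assumption: the SMILES holds no stereocentre, and the diaryl ether axis has H as one of its four ortho groups and rotates freely, so the target is achiral and there is no enantiomer to select.

**Step 1**
Reactants: 1 2,6-dibromoanisole
Product: 2 2-(3,5-dibromo-4-methoxyphenyl)-4,4,5,5-tetramethyl-1,3,2-dioxaborolane
Conditions: HBpin (1.5 equiv), [Ir(OMe)(cod)]2 (1 mol %), 4,4'-di-tert-butyl-2,2'-bipyridine (2 mol %), THF, 60 °C, 12 h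
Reagents that add atoms: pinacolborane, CC1(C)OBOC1(C)C
Why: Iridium-catalysed aromatic C–H borylation is sterically controlled, so only C4–H, the one C–H of 1 without an ortho substituent, is borylated while the C–Br bonds and the OMe group are left alone; no stereocentre is formed.

**Step 2**
Reactants: 2 2-(3,5-dibromo-4-methoxyphenyl)-4,4,5,5-tetramethyl-1,3,2-dioxaborolane
Product: 3 3,5-dibromo-4-methoxyphenol
Conditions: 30% aq H2O2 (3 equiv), NaOH (1.5 equiv), THF/H2O, 0 °C to rt, 1 h; then 1 M HCl
Reagents that add atoms: hydrogen peroxide, OO
Why: Standard ipso-hydroxylation (oxidation) of an arylboronic ester by basic hydrogen peroxide puts the OH exactly where boron stood and does not touch the aryl bromides or the methyl ether; no stereocentre is formed.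

**Step 3**
Reactants: 3 3,5-dibromo-4-methoxyphenol
Product: 4 2,3,5-tribromo-4-methoxyphenol
Conditions: NBS (1.00 equiv, portionwise), MeCN, −10 °C to 0 °C, dark, 2 h
Reagents that add atoms: N-bromosuccinimide, O=C1CCC(=O)N1Br
Why: Electrophilic aromatic bromination (SEAr) is steered by the free OH: the para position carries OMe, the two ortho positions are equivalent, and the first new bromine deactivates the ring, so one equivalent of NBS at low temperature stops at 4; no stereocentre is formed.

**Step 4**
Reactants: 4 2,3,5-tribromo-4-methoxyphenol (about half of the batch; the rest is kept for step 5)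
Product: 6 2,3,5-tribromocyclohexa-2,5-diene-1,4-dione (tribromo-1,4-benzoquinone), via hemiketal dienone 5 (not isolated)
Conditions: PhI(OCOCF3)2 (1.1 equiv), MeCN/H2O 4:1, 0 °C, 30 min
Reagents that add atoms: water, O
Why: Hypervalent iodine oxidative dearomatisation of a 4-alkoxyphenol (oxidative demethylation): water adds para to the phenol oxygen at C4 and hemiketal 5 loses methanol to give the quinone, the C–Br bonds being inert; the stereocentre of 5 is transient and racemic.

**Step 5**
Reactants: 4 2,3,5-tribromo-4-methoxyphenol; 6 2,3,5-tribromocyclohexa-2,5-diene-1,4-dione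
Product: 8 2,3,5-tribromo-6-(2,3,5-tribromo-4-methoxyphenoxy)benzene-1,4-diol, via dienone adduct 7 (not isolated)
Conditions: 4 (1.2 equiv), n-Bu4NOAc (10 mol %), MeCN, −20 °C, Ar, dark; 6 (1.0 equiv) in MeCN added over 3 h; then rt, 6 h; 1 M HCl work-up
Reagents that add atoms: none
Why: Proposed new method: a base-catalysed, redox-neutral conjugate hydroaryloxylation of a polyhaloquinone, in which acetate deprotonates the more acidic 4 to a naked tetrabutylammonium aryloxide that attacks C6 of 6, the only unsubstituted and least hindered quinone carbon, giving an enolate on O4 stabilised by the bromine on C5; the C6–H of dienone 7 is then shuttled to O1 by the AcOH/4 pair, so irreversible aromatisation gives 8, returns the aryloxide, and places every atom of 4 and 6 in 8; the competing addition–elimination at a C–Br carbon releases bromide and turns active aryloxide into inert n-Bu4NBr, which caps that by-product at the catalyst loading; a non-coordinating cation is chosen because a Lewis acid would bind the less hindered O1 and activate the brominated carbons C3 and C5 instead; C-arylation is disfavoured because the one free carbon of 4 is deactivated by three bromines; hydrogen exchange between 8 and 6 and semiquinone formation are reversible, and since the addition is the only irreversible sink of a manifold that keeps its redox count, slow addition of 6 to excess 4 funnels the mixture to 8; both new OH groups of 8 are flanked by two ortho substituents and are poorer nucleophiles than 4; the stereocentre at C6 of 7 is racemic and vanishes on aromatisation; closest known reaction types are the 1,4-addition/aromatisation of HBr, sulfinic acids and thiols to quinones, the base-catalysed oxa-Michael addition, and the aryloxide addition–elimination on perhaloquinones.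

**Step 6**
Reactants: 8 2,3,5-tribromo-6-(2,3,5-tribromo-4-methoxyphenoxy)benzene-1,4-diol
Product: 9 2,3,5-tribromo-6-(2,3,5-tribromo-4-hydroxyphenoxy)benzene-1,4-diol
Conditions: BBr3 (5 equiv), CH2Cl2, −78 °C to rt, 12 h, Ar; then ice/H2O
Reagents that add atoms: none
Why: Lewis acid-mediated aryl methyl ether cleavage by BBr3 is standard for methoxylated polybrominated diphenyl ethers: the OMe group twisted by two ortho bromines has a basic oxygen whose methyl is taken by bromide, while the diaryl ether, the C–Br bonds and the free OH groups (recovered on hydrolysis) survive, and the acidic medium avoids a base-induced Smiles migration of ring A; the product is achiral.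

**Compound list**
1 | 2,6-dibromoanisole (1,3-dibromo-2-methoxybenzene) | COc1c(Br)cccc1Br | starting material
2 | 2-(3,5-dibromo-4-methoxyphenyl)-4,4,5,5-tetramethyl-1,3,2-dioxaborolane | COc1c(Br)cc(cc1Br)B1OC(C)(C)C(C)(C)O1 | intermediate
3 | 3,5-dibromo-4-methoxyphenol | COc1c(Br)cc(O)cc1Br | intermediate
4 | 2,3,5-tribromo-4-methoxyphenol (OH between H and Br; OMe between two Br) | COc1c(Br)cc(O)c(Br)c1Br | intermediate
5 | 2,3,5-tribromo-4-hydroxy-4-methoxycyclohexa-2,5-dien-1-one (racemic hemiketal; not isolated) | COC1(O)C(Br)=CC(=O)C(Br)=C1Br | intermediate
6 | 2,3,5-tribromocyclohexa-2,5-diene-1,4-dione | O=C1C=C(Br)C(=O)C(Br)=C1Br | intermediate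
7 | 2,3,5-tribromo-4-hydroxy-6-(2,3,5-tribromo-4-methoxyphenoxy)cyclohexa-2,4-dien-1-one (racemic; not isolated) | O=C1C(Br)=C(Br)C(O)=C(Br)C1Oc1cc(Br)c(OC)c(Br)c1Br | intermediate
8 | 2,3,5-tribromo-6-(2,3,5-tribromo-4-methoxyphenoxy)benzene-1,4-diol | COc1c(Br)cc(Oc2c(O)c(Br)c(Br)c(O)c2Br)c(Br)c1Br | intermediate
9 | 2,3,5-tribromo-6-(2,3,5-tribromo-4-hydroxyphenoxy)benzene-1,4-diol (achiral) | Oc1c(Br)cc(Oc2c(O)c(Br)c(Br)c(O)c2Br)c(Br)c1Br | target

**Total step count:** 6. **Longest linear sequence:** 6 (1 → 2 → 3 → 4 → 6 → 8 → 9).

**Three steps most likely to fail**

**Step 5 (the proposed new step).**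
- Attack at a C–Br carbon may be fast enough to kill the catalytic aryloxide early.
- The more acidic product 8, or semiquinone anions, may hold the base and stall turnover.
- The hindered OH groups of 8 may add to further 6.

The fallback uses known chemistry, sets out from 4 and comes back at 8. Phenol 4 is stirred with K2CO3 (1.0 equiv) and an excess (3 equiv) of commercial bromanil (2,3,5,6-tetrabromo-1,4-benzoquinone, O=C1C(Br)=C(Br)C(=O)C(Br)=C1Br) in MeCN at 0 °C. The well-established aryloxide addition–elimination on a perhaloquinone replaces one bromine and gives 2,3,5-tribromo-6-(2,3,5-tribromo-4-methoxyphenoxy)cyclohexa-2,5-diene-1,4-dione F1. After removal of the surplus bromanil, this quinone is reduced with Na2S2O4 in THF/H2O to 8. Step 4 and quinone 6 are then not needed. The same Na2S2O4 treatment also rescues a run of step 5 in which part of 8 has been over-oxidised.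

**Step 4.** The OMe group is twisted out of conjugation and C4 is flanked by two bromines. Water may therefore add slowly, or trifluoroacetate or water may attack at the open C6, and 6 is sensitive to nucleophiles and light on isolation. The fallback sets out from 4 and comes back at 6. The methyl ether is cleaved first with BBr3 in CH2Cl2 to give 2,3,5-tribromobenzene-1,4-diol F2. This is then simply dehydrogenated with activated MnO2 in CH2Cl2 to 6, so no nucleophile has to reach the hindered C4.

**Step 3.** A second bromination to the tetrabromide, or ipso attack at C4 with oxidation to a dibromoquinone, may erode the yield and give mixtures that are hard to separate. The fallback sets out from 3 and comes back at 4.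
- Phenol 3 is protected with MOMCl and i-Pr2NEt as 1,3-dibromo-2-methoxy-5-(methoxymethoxy)benzene F3.
- One equivalent of TMPMgCl·LiCl in THF at −20 °C removes one of the two equivalent protons between OMOM and Br. This gives [2,4-dibromo-3-methoxy-6-(methoxymethoxy)phenyl]magnesium chloride F4.
- Quenching with BrCl2CCCl2Br gives 1,3,4-tribromo-2-methoxy-5-(methoxymethoxy)benzene F5.
- HCl in MeOH removes the MOM group and gives 4.

The number of bromines is then set by the equivalent of base, not by relative bromination rates.

**Further compounds**
F1 | step 5 | 2,3,5-tribromo-6-(2,3,5-tribromo-4-methoxyphenoxy)cyclohexa-2,5-diene-1,4-dione | COc1c(Br)cc(OC2=C(Br)C(=O)C(Br)=C(Br)C2=O)c(Br)c1Br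
F2 | step 4 | 2,3,5-tribromobenzene-1,4-diol | Oc1cc(Br)c(O)c(Br)c1Br
F3 | step 3 | 1,3-dibromo-2-methoxy-5-(methoxymethoxy)benzene | COCOc1cc(Br)c(OC)c(Br)c1
F4 | step 3 | [2,4-dibromo-3-methoxy-6-(methoxymethoxy)phenyl]magnesium chloride | COCOc1cc(Br)c(OC)c(Br)c1[Mg]Cl
F5 | step 3 | 1,3,4-tribromo-2-methoxy-5-(methoxymethoxy)benzene | COCOc1cc(Br)c(OC)c(Br)c1Br
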